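- Count partner B.

| setting | gamma | Friday's | Thursday's |
|---|---|---|---|
| substrate | 0.48 M | 0.48 M | 0.48 M |
| partner B | 0.83 M | 1.20 M | 1.80 M |
| solid partner | 1.2 M | 1.20 M | 1.20 M |
| remark | run made earlier |  |  |
| time |  | 20 h | 20 h |

gamma run (percent of the substrate charged)

| time / h | target / % | isomer of the product / % | homo product / % | substrate / % |
|---|---|---|---|---|
| 5.00 | 5.3 | 4.3 | 9.2 | 69.1 |
| 10.0 | 5.6 | 9.2 | 14.7 | 63.8 |
| 15.0 | 5.0 | 11.0 | 16.9 | 63.8 |
| 20.0 | 5.2 | 11.0 | 17.7 | 62.8 |

(readings scatter by 0.3 percentage points)

1. which of these there is most of at the end, counted by the substrate in it, Friday's (isomer of the product / substrate / target / homo product)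
2. which of these there is most of at the end, counted by the substrate in it, Thursday's (isomer of the product / substrate / target / homo product)
3. amount of the one of these that there is most of at the end, in percent of the substrate charged, Friday's
4. amount of the one of these that there is most of at the end, in percent of the substrate charged, Thursday's

- percentages count the substrate that a species holds: one homo product counts as two
- solid, in amounts per volume of the solution: solid partner
- at the start none of the solid partner is in solution

- Turn the time first: by hand a longer run should take more substrate, but the gamma run's substrate moves from 63.8% at 10.0 h to 62.8% at 20.0 h, so assume that this flask has stalled and that partner B, its limiting reagent, is what ended it, which is an assumption because no reading of partner B exists.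
- Turn partner B next: take the substrate's rate of loss over partner B's as a constant and integrate from the charge to the stall, which gives substrate lost = φ × partner B charged, where φ, the substrate lost per partner B charged, is 0.215 in the gamma run.
- Split what is lost by the gamma run's shares: homo product holds 47.6% of the lost substrate at 20.0 h, which is more than isomer of the product or target hold.
- For Friday's, φ gives a loss of 53.8%, so substrate stays at 46.2% and leads homo product at 25.6%.
- For Thursday's, φ gives a loss of 80.7%, so homo product at 38.4% passes substrate at 19.3%, but trust this less, since Thursday's partner B stands above the solid partner and the gamma run's stood below it.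
- The forecast names substrate at 47% (40% to 54%) for Friday's and homo product at 35% (27% to 45%) for Thursday's, holding that “partner B is the likely candidate”, and my reckoning names the same species but puts Friday's substrate lower and Thursday's homo product higher.
- Friday's ends with substrate at 44.9% and Thursday's with homo product at 40.5%, and Friday's keeps 0.012% of its partner B against 45% of its substrate.

    partner B + partner A → second intermediate (k = 2.50 M⁻¹ h⁻¹)
    target ⇌ isomer of the product (K = 2.20, k = 0.490 h⁻¹)
    solid partner ⇌ partner A, rate k3*(cs3 - [partner A]) while solid is left; crystals form when [partner A] > cs3 (solubility = 0.370 M, k = 0.350 h⁻¹)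
    second intermediate → side product (k = 0.620 h⁻¹)
    substrate + partner B → open intermediate (k = 0.140 M⁻¹ h⁻¹)
    2 open intermediate → homo product (k = 1.30 M⁻¹ h⁻¹)
    open intermediate + second intermediate → target (k = 1.60 M⁻¹ h⁻¹)

- Put φ on a flask like Friday's but charged with 0.48 M of partner B: the loss comes to 21.5%, which leaves 78.5% of the substrate, and that flask holds 81% at 20.0 h.

(The data were computed with made-up constants; the scatter is artificial.)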